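The earlier runs and the new flask were computed with made-up constants, noise included.

I rank these flasks by one number: for theta it is 1.17, the cover, the nucleophile charged over twice the electrophile charged.

| setting | midnight | spring | theta | beta | eta |
|---|---|---|---|---|---|
| electrophile | 0.26 M | 0.26 M | 0.26 M | 0.26 M | 0.26 M |
| nucleophile | 0.27 M | 0.54 M | 0.610 M | 0.790 M | 0.470 M |
| remark | run made earlier | run made earlier |  |  |  |
| time |  |  | 2.5 d | 2.5 d | 2.5 d |

- midnight (time / h: electrophile / %, product / %): 2.50: 91, 6; 8.00: 79, 16; 15.0: 65, 21; 20.0: 58, 21; 30.0: 52, 34
- spring (time / h: electrophile / %, product / %): 6.00: 73, 23; 12.0: 61, 35; 20.0: 44, 46; 25.0: 35, 51; 30.0: 36, 52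

(standard deviation of a reading: 2 percentage points)

- in percentages every species weighs as the electrophile in it: one homo dimer counts as two
- the earlier runs were read with a standard deviation of 2 percentage points
- steps thought possible: electrophile + nucleophile -> acid set free + product; nucleophile + acid set free <-> protonated nucleophile; 2 electrophile -> homo dimer

- part of the electrophile that has reacted at the end, theta
- part of the electrophile that has reacted at the end, beta
- part of the electrophile that has reacted at the end, eta
- what raising the concentration of nucleophile from its lowest to its highest value here does to the part of the electrophile that has reacted (changes below 5 percentage points count as none) (it falls / no change / it rises)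

1. First way, by counting. Each turn of the product step uses one nucleophile and sets one acid free. If a second nucleophile takes that acid, the toll is two per turn, and the free fraction of the nucleophile is one minus the product fraction over the cover.

2. Second way, from the spring run. With twice the nucleophile of the midnight run, it gains product twice as fast, so I read the rate as following free nucleophile. Product gain per mean electrophile fraction is 0.0443 h⁻¹ up to 6.00 h, but 0.0256 h⁻¹ from 12.0 h to 25.0 h. That fall, set against the mean product of each stretch, reads as a toll of 2.41.

3. The two ways part, so I test the reading. A toll of two asks for a late gain of 18 percentage points, and the readings show 16 points. The gap of 2.2 points is the size of the scatter of a single reading, 2 points, so the reading cheats and I keep two.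

4. Eta has a cover of 0.904, below 1, so by this count, homo dimer aside, its nucleophile is the limiting reagent. Beta has 1.52. At equal product, beta keeps more free nucleophile than eta, so I expect a rise, and I put no percentage of my own on it.

5. The forecast gives 84 % (79 % to 89 %) for theta, 91 % (86 % to 95 %) for beta and 77 % (71 % to 83 %) for eta, and says it rises. It counts the same toll: “the released acid removes a second nucleophile”

6. Theta ends with 85.9 % of its electrophile reacted, beta 92.4 % and eta 78.5 %; with more nucleophile it rises, by 14 points.

    electrophile + nucleophile → acid set free + product (k = 0.0845 M⁻¹ h⁻¹)
    nucleophile + acid set free ⇌ protonated nucleophile, settled at all times (K = 400 M⁻¹)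
    2 electrophile → homo dimer (k = 0.0227 M⁻¹ h⁻¹)

7. Theta holds 73.0 % product at 2.50 d. Over its cover that gives a free fraction of 37.6 %, and theta keeps 38 % of its nucleophile free. A flask like eta but charged with 1.2 M of nucleophile has a cover of 2.31 and ends with 92.3 % product, which gives 60.0 %; that flask keeps 60 % free.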